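Retrosynthesis: after removal of two silyl ethers, the dihydropyranone ring (O1'–C2'(CH3)–C3'H2–C4'(=O)–C5'H=C6') is cut at C4'–C5', which leads back to a 3-(1-alkoxyvinyl)coumarin whose ether chain ends in a pyrrolidine amide (a dormant acyl group at C4').
Further cuts: C3–C6' (Mizoroki–Heck coupling of a 3-bromocoumarin with a chiral vinyl ether), the lactone and C3=C4 of the coumarin (Knoevenagel condensation with Meldrum's acid), the ring formyl carbon (orthoformate), and the aryl–CH(CH3) bond (aryllithium plus trans-epoxide).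
Forward order: the benzene ring is substituted, the side chain attached, a temporary isochromenone oxygen ring masks the salicylaldehyde, the coumarin ring is made, C3 is brominated and coupled, the pyranone ring is closed last, and the silyl groups are removed.
Enabling feature: the CH2 terminus C5' of the 1-alkoxyvinyl group on coumarin C3 is the only nucleophilic carbon (a 2-alkoxy-1,3-diene with C3=C4; the cation left at C6' is stabilised by O1' and by the 7-silyloxy benzo ring) and lies 1,6 to the amide carbon C4' through C6', O1', C2' and C3'.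
Stereochemistry: both side-chain centres come from (2R,3R)-2,3-dimethyloxirane (SN2 inversion at the attacked carbon); C2' comes from ethyl (3S)-3-hydroxybutanoate and meets no strong base after the vinyl ether is made.
Key step: step 12

Remark: TBS is tert-butyldimethylsilyl; the ortho-hydroxy aldehyde carrying the free side-chain alcohol is handled as its cyclodehydrated quinone methide 9, the form in which such hydroxy aldehydes are isolated and which reacts at C1 as the aldehyde.

Step 1
Reactants: 1 1,3-bis(benzyloxy)-5-bromobenzene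
Product: 3 2,4-bis(benzyloxy)-6-bromobenzaldehyde, via iminium dichlorophosphate 2 (not isolated)
Conditions: POCl3, DMF, 0 → 80 °C; then aq. NaOAc, rt
Reagents that add atoms: N,N-dimethylformamide (CN(C)C=O); water (O)
Why: Vilsmeier–Haack formylation of the doubly activated ring should occur para to one benzyloxy group and ortho to the other at the carbon next to bromine, since the site between the two ether groups is the more hindered one.

Step 2
Reactants: 3 2,4-bis(benzyloxy)-6-bromobenzaldehyde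
Product: 4 1,5-bis(benzyloxy)-3-bromo-2-methylbenzene
Conditions: Et3SiH, CF3CO2H, CH2Cl2, 0 °C → rt
Reagents that add atoms: none
Why: Ionic hydrogenation (silane/acid deoxygenation) should work because the benzylic cation is stabilised by the ortho and para alkoxy groups, and it leaves the aryl bromide and the benzyl ethers untouched.

Step 3
Reactants: 4 1,5-bis(benzyloxy)-3-bromo-2-methylbenzene; 5 (2R,3R)-2,3-dimethyloxirane
Product: 7 (2R,3R)-3-[3,5-bis(benzyloxy)-2-methylphenyl]butan-2-ol, via aryllithium 6 (not isolated)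
Conditions: n-BuLi, THF, −78 °C; then 5, BF3·OEt2, −78 °C
Reagents that add atoms: none
Why: Bromine–lithium exchange gives aryllithium 6, whose BF3-promoted SN2 opening of the C2-symmetric trans-epoxide (both carbons equivalent) inverts the attacked carbon, so that the new benzylic centre is R and the untouched carbinol centre stays R.

Step 4
Reactants: 7 (2R,3R)-3-[3,5-bis(benzyloxy)-2-methylphenyl]butan-2-ol
Product: 8 5-[(2R,3R)-3-hydroxybutan-2-yl]-4-methylbenzene-1,3-diol
Conditions: H2 (1 atm), 10% Pd/C, EtOAc/MeOH, rt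
Reagents that add atoms: none
Why: Hydrogenolysis of the two benzyl aryl ethers over Pd/C is routine and cannot affect the saturated side chain or its stereocentres.

Step 5
Reactants: 8 5-[(2R,3R)-3-hydroxybutan-2-yl]-4-methylbenzene-1,3-diol
Product: 9 (3R,4R)-8-hydroxy-3,4,5-trimethyl-3,4-dihydro-6H-isochromen-6-one
Conditions: HC(OEt)3, CF3CO2H, CH2Cl2, 0 °C → rt
Reagents that add atoms: triethyl orthoformate (CCOC(OCC)OCC)
Why: Acid-promoted orthoformate formylation (electrophilic aromatic substitution by a dialkoxycarbenium ion, delivered after exchange onto the side-chain hydroxyl) should attack the ring carbon that is next to the side chain, ortho to one hydroxyl and para to the other, and loss of ethanol closes the six-membered oxygen ring to the vinylogous-ester quinone methide without touching either stereocentre.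

Step 6
Reactants: 9 (3R,4R)-8-hydroxy-3,4,5-trimethyl-3,4-dihydro-6H-isochromen-6-one; 10 2,2-dimethyl-1,3-dioxane-4,6-dione (Meldrum's acid)
Product: 11 7-hydroxy-5-[(2R,3R)-3-hydroxybutan-2-yl]-6-methyl-2-oxo-2H-chromene-3-carboxylic acid
Conditions: piperidinium acetate (cat.), EtOH/H2O, 50 °C
Reagents that add atoms: none
Why: In this Knoevenagel condensation Meldrum's acid adds to C1 of 9 (which in aqueous ethanol equilibrates with the ring-opened ortho-hydroxy aldehyde), the neighbouring phenol is acylated with loss of acetone, and E1cB cleavage of the benzylic C1–O bond releases the side-chain alcohol and gives the conjugated coumarin-3-carboxylic acid.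

Step 7
Reactants: 11 7-hydroxy-5-[(2R,3R)-3-hydroxybutan-2-yl]-6-methyl-2-oxo-2H-chromene-3-carboxylic acid
Product: 13 7-(TBSO)-5-[(2R,3R)-3-(TBSO)butan-2-yl]-6-methyl-2-oxo-2H-chromene-3-carboxylic acid, via silyl ester 12 (not isolated)
Conditions: TBSOTf, 2,6-lutidine, CH2Cl2, 0 °C → rt; then THF/H2O/AcOH, rt
Reagents that add atoms: tert-butyldimethylsilyl triflate (CC(C)(C)[Si](C)(C)OS(=O)(=O)C(F)(F)F)
Why: The silyl triflate with a hindered pyridine base silylates the phenol, the hindered secondary alcohol and the acid, and the labile silyl ester 12 is hydrolysed selectively on aqueous work-up.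

Step 8
Reactants: 13 7-(TBSO)-5-[(2R,3R)-3-(TBSO)butan-2-yl]-6-methyl-2-oxo-2H-chromene-3-carboxylic acid
Product: 14 3-bromo-7-(TBSO)-5-[(2R,3R)-3-(TBSO)butan-2-yl]-6-methyl-2H-chromen-2-one
Conditions: N-bromosuccinimide, LiOAc (cat.), MeCN/H2O, rt
Reagents that add atoms: N-bromosuccinimide (O=C1CCC(=O)N1Br)
Why: In this Hunsdiecker-type bromodecarboxylation electrophilic bromine attacks C3 ipso to the carboxylate, the cation at C4 is stabilised by the para silyloxy group, and loss of CO2 restores the C3=C4 bond with bromine on C3.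

Step 9
Reactants: 15 ethyl (3S)-3-hydroxybutanoate
Product: 16 (3S)-3-hydroxy-1-(pyrrolidin-1-yl)butan-1-one
Conditions: pyrrolidine (neat), 80 °C
Reagents that add atoms: pyrrolidine (C1CCNC1)
Why: Aminolysis of the ester by the nucleophilic secondary amine gives the tertiary amide without touching the carbinol centre, which stays S.

Step 10
Reactants: 16 (3S)-3-hydroxy-1-(pyrrolidin-1-yl)butan-1-one
Product: 17 (3S)-3-(ethenyloxy)-1-(pyrrolidin-1-yl)butan-1-one
Conditions: butyl vinyl ether (excess, as solvent), Pd(OCOCF3)2, 4,7-diphenyl-1,10-phenanthroline, Et3N (cat.), 75 °C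
Reagents that add atoms: butyl vinyl ether (C=COCCCC)
Why: Palladium-catalysed transfer vinylation (transetherification by oxypalladation and de-oxypalladation) moves the vinyl group onto the secondary alcohol without breaking the C–O bond at the stereocentre, and the excess of butyl vinyl ether drives the equilibrium.

Step 11
Reactants: 14 3-bromo-7-(TBSO)-5-[(2R,3R)-3-(TBSO)butan-2-yl]-6-methyl-2H-chromen-2-one; 17 (3S)-3-(ethenyloxy)-1-(pyrrolidin-1-yl)butan-1-one
Product: 18 7-(TBSO)-5-[(2R,3R)-3-(TBSO)butan-2-yl]-6-methyl-3-(1-{[(2S)-4-oxo-4-(pyrrolidin-1-yl)butan-2-yl]oxy}ethenyl)-2H-chromen-2-one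
Conditions: Pd(OAc)2, 1,3-bis(diphenylphosphino)propane, AgOTf, Et3N, DMF, 80 °C
Reagents that add atoms: none
Why: A Mizoroki–Heck reaction run on the cationic pathway (bidentate phosphine, bromide removed by silver) couples at the oxygen-bearing carbon of the electron-rich vinyl ether, and β-hydride elimination then leaves the 1,1-disubstituted 1-alkoxyvinyl group on C3.

Step 12
Reactants: 18 7-(TBSO)-5-[(2R,3R)-3-(TBSO)butan-2-yl]-6-methyl-3-(1-{[(2S)-4-oxo-4-(pyrrolidin-1-yl)butan-2-yl]oxy}ethenyl)-2H-chromen-2-one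
Product: 21 7-(TBSO)-5-[(2R,3R)-3-(TBSO)butan-2-yl]-6-methyl-3-[(2S)-2-methyl-4-oxo-3,4-dihydro-2H-pyran-6-yl]-2H-chromen-2-one, via O-triflyl iminium triflate 19 (not isolated), via vinylogous iminium triflate 20 (not isolated)
Conditions: Tf2O, 2,6-di-tert-butyl-4-methylpyridine, CH2Cl2, −78 → 0 °C; then aq. NaOAc/AcOH (pH 5), THF, rt
Reagents that add atoms: water (O)
Why: Tf2O triflates the amide oxygen, the most Lewis-basic site, to give the O-triflyl iminium ion 19, whose carbon C4' is attacked by the terminal carbon C5' of the 1-alkoxyvinyl group; loss of triflate and then of the C5' proton to the hindered pyridine gives the push–pull iminium salt 20, and buffered water exchanges C4'=N+ for C4'=O. The closest known reaction type is the Vilsmeier–Haack acylation of enol ethers, in its intramolecular variant in which a triflic-anhydride-activated tertiary amide is trapped by a tethered π-nucleophile. The pyranone ring (O1', C2', C3', C4', C5', C6') closes in the 6-(enolendo)-exo-trig mode, the attacking C5'=C6' bond ending inside the ring and the C4'=N+ bond lying outside it. No stereocentre is created, and C2' should keep the S configuration brought in by 15 because the medium is never basic, so that enolisation at C3' and E1cB loss of the enol oxygen from C2' are excluded. The step needs chemoselective activation of the amide beside the lactone, the two silyl ethers and the dienyl ether, which the much higher nucleophilicity of the amide oxygen at −78 °C should secure, and it needs bond formation at C5' only, which is secured because C5' is the single nucleophilic carbon (the cation left at C6' is stabilised by O1' and, through C3=C4, by the para silyloxy group) and because the only other closure open to the iminium carbon, a [2+2] addition across C5'=C6', would fuse a four-membered carbocycle onto an oxetane.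

Step 13
Reactants: 21 7-(TBSO)-5-[(2R,3R)-3-(TBSO)butan-2-yl]-6-methyl-3-[(2S)-2-methyl-4-oxo-3,4-dihydro-2H-pyran-6-yl]-2H-chromen-2-one
Product: 22 7-hydroxy-5-[(2R,3R)-3-hydroxybutan-2-yl]-6-methyl-3-[(2S)-2-methyl-4-oxo-3,4-dihydro-2H-pyran-6-yl]-2H-chromen-2-one
Conditions: HF·pyridine, THF/pyridine, 0 °C → rt
Reagents that add atoms: none
Why: Cleavage of the aryl and the alkyl silyl ether with buffered HF·pyridine is non-basic, so the base-sensitive dihydropyranone (retro-oxa-Michael at C2') and the lactone should not be endangered.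

Compound list
1 | 1,3-bis(benzyloxy)-5-bromobenzene | Brc1cc(OCc2ccccc2)cc(OCc2ccccc2)c1 | starting material
2 | N-{[2,4-bis(benzyloxy)-6-bromophenyl]methylidene}-N-methylmethanaminium dichlorophosphate | C[N+](C)=Cc1c(Br)cc(OCc2ccccc2)cc1OCc1ccccc1.[O-]P(=O)(Cl)Cl | intermediate
3 | 2,4-bis(benzyloxy)-6-bromobenzaldehyde | O=Cc1c(Br)cc(OCc2ccccc2)cc1OCc1ccccc1 | intermediate
4 | 1,5-bis(benzyloxy)-3-bromo-2-methylbenzene | Cc1c(Br)cc(OCc2ccccc2)cc1OCc1ccccc1 | intermediate
5 | (2R,3R)-2,3-dimethyloxirane | C[C@H]1O[C@@H]1C | starting material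
6 | [3,5-bis(benzyloxy)-2-methylphenyl]lithium | [Li]c1cc(OCc2ccccc2)cc(OCc2ccccc2)c1C | intermediate
7 | (2R,3R)-3-[3,5-bis(benzyloxy)-2-methylphenyl]butan-2-ol | Cc1c(OCc2ccccc2)cc(OCc2ccccc2)cc1[C@@H](C)[C@@H](C)O | intermediate
8 | 5-[(2R,3R)-3-hydroxybutan-2-yl]-4-methylbenzene-1,3-diol | Cc1c(O)cc(O)cc1[C@@H](C)[C@@H](C)O | intermediate
9 | (3R,4R)-8-hydroxy-3,4,5-trimethyl-3,4-dihydro-6H-isochromen-6-one | CC1=C2[C@@H](C)[C@@H](C)OC=C2C(O)=CC1=O | intermediate
10 | 2,2-dimethyl-1,3-dioxane-4,6-dione (Meldrum's acid) | CC1(C)OC(=O)CC(=O)O1 | starting material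
11 | 7-hydroxy-5-[(2R,3R)-3-hydroxybutan-2-yl]-6-methyl-2-oxo-2H-chromene-3-carboxylic acid | Cc1c(O)cc2oc(=O)c(C(=O)O)cc2c1[C@@H](C)[C@@H](C)O | intermediate
12 | tert-butyldimethylsilyl 7-[(tert-butyldimethylsilyl)oxy]-5-[(2R,3R)-3-[(tert-butyldimethylsilyl)oxy]butan-2-yl]-6-methyl-2-oxo-2H-chromene-3-carboxylate | Cc1c(O[Si](C)(C)C(C)(C)C)cc2oc(=O)c(C(=O)O[Si](C)(C)C(C)(C)C)cc2c1[C@@H](C)[C@@H](C)O[Si](C)(C)C(C)(C)C | intermediate
13 | 7-[(tert-butyldimethylsilyl)oxy]-5-[(2R,3R)-3-[(tert-butyldimethylsilyl)oxy]butan-2-yl]-6-methyl-2-oxo-2H-chromene-3-carboxylic acid | Cc1c(O[Si](C)(C)C(C)(C)C)cc2oc(=O)c(C(=O)O)cc2c1[C@@H](C)[C@@H](C)O[Si](C)(C)C(C)(C)C | intermediate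
14 | 3-bromo-7-[(tert-butyldimethylsilyl)oxy]-5-[(2R,3R)-3-[(tert-butyldimethylsilyl)oxy]butan-2-yl]-6-methyl-2H-chromen-2-one | Cc1c(O[Si](C)(C)C(C)(C)C)cc2oc(=O)c(Br)cc2c1[C@@H](C)[C@@H](C)O[Si](C)(C)C(C)(C)C | intermediate
15 | ethyl (3S)-3-hydroxybutanoate | CCOC(=O)C[C@H](C)O | starting material
16 | (3S)-3-hydroxy-1-(pyrrolidin-1-yl)butan-1-one | C[C@H](O)CC(=O)N1CCCC1 | intermediate
17 | (3S)-3-(ethenyloxy)-1-(pyrrolidin-1-yl)butan-1-one | C=CO[C@@H](C)CC(=O)N1CCCC1 | intermediate
18 | 7-[(tert-butyldimethylsilyl)oxy]-5-[(2R,3R)-3-[(tert-butyldimethylsilyl)oxy]butan-2-yl]-6-methyl-3-(1-{[(2S)-4-oxo-4-(pyrrolidin-1-yl)butan-2-yl]oxy}ethenyl)-2H-chromen-2-one | Cc1c(O[Si](C)(C)C(C)(C)C)cc2oc(=O)c(C(=C)O[C@@H](C)CC(=O)N3CCCC3)cc2c1[C@@H](C)[C@@H](C)O[Si](C)(C)C(C)(C)C | intermediate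
19 | 1-[(3S)-3-({1-[7-(TBSO)-5-[(2R,3R)-3-(TBSO)butan-2-yl]-6-methyl-2-oxo-2H-chromen-3-yl]ethenyl}oxy)-1-(trifluoromethanesulfonyloxy)butylidene]pyrrolidin-1-ium trifluoromethanesulfonate | Cc1c(O[Si](C)(C)C(C)(C)C)cc2oc(=O)c(C(=C)O[C@@H](C)CC(OS(=O)(=O)C(F)(F)F)=[N+]3CCCC3)cc2c1[C@@H](C)[C@@H](C)O[Si](C)(C)C(C)(C)C.[O-]S(=O)(=O)C(F)(F)F | intermediate
20 | 1-[(2S)-6-[7-(TBSO)-5-[(2R,3R)-3-(TBSO)butan-2-yl]-6-methyl-2-oxo-2H-chromen-3-yl]-2-methyl-2,3-dihydro-4H-pyran-4-ylidene]pyrrolidin-1-ium trifluoromethanesulfonate | Cc1c(O[Si](C)(C)C(C)(C)C)cc2oc(=O)c(C3=CC(=[N+]4CCCC4)C[C@H](C)O3)cc2c1[C@@H](C)[C@@H](C)O[Si](C)(C)C(C)(C)C.[O-]S(=O)(=O)C(F)(F)F | intermediate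
21 | 7-[(tert-butyldimethylsilyl)oxy]-5-[(2R,3R)-3-[(tert-butyldimethylsilyl)oxy]butan-2-yl]-6-methyl-3-[(2S)-2-methyl-4-oxo-3,4-dihydro-2H-pyran-6-yl]-2H-chromen-2-one | Cc1c(O[Si](C)(C)C(C)(C)C)cc2oc(=O)c(C3=CC(=O)C[C@H](C)O3)cc2c1[C@@H](C)[C@@H](C)O[Si](C)(C)C(C)(C)C | intermediate
22 | 7-hydroxy-5-[(2R,3R)-3-hydroxybutan-2-yl]-6-methyl-3-[(2S)-2-methyl-4-oxo-3,4-dihydro-2H-pyran-6-yl]-2H-chromen-2-one | Cc1c(O)cc2oc(=O)c(C3=CC(=O)C[C@H](C)O3)cc2c1[C@@H](C)[C@@H](C)O | target

Total step count: 13. Longest linear sequence: 11 steps (steps 1–8, 11, 12, 13); steps 9 and 10 form the side branch.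

Steps most likely to fail

Step 11. The risk is insertion at the wrong carbon of the vinyl ether (linear, β-coupled product) or hydrolytic loss of the dienyl ether through the ammonium salt formed during the coupling. The fallback sets out from 14 and transfers a preformed α-alkoxyvinyl group, which removes the regiochemical question. Stille coupling of 14 with tributyl(1-ethoxyvinyl)stannane (Pd(PPh3)4, toluene, 100 °C) should give 7-(TBSO)-5-[(2R,3R)-3-(TBSO)butan-2-yl]-3-(1-ethoxyethenyl)-6-methyl-2H-chromen-2-one F1. Pyridinium tosylate-catalysed addition of alcohol 16 across the enol ether should give the mixed ketal 7-(TBSO)-5-[(2R,3R)-3-(TBSO)butan-2-yl]-3-(1-ethoxy-1-{[(2S)-4-oxo-4-(pyrrolidin-1-yl)butan-2-yl]oxy}ethyl)-6-methyl-2H-chromen-2-one F2 (both epimers at the ketal carbon). Me3SiOTf/i-Pr2NEt should then remove the less hindered ethoxy group together with a proton of the adjacent methyl group and give 18, where the route is rejoined.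

Step 12. The risk is C-triflylation of the dienyl ether, fragmentation of the activated amide by loss of the enol oxygen from C2' (giving a crotonoyl iminium ion), or ring opening at C6' during hydrolysis. The fallback sets out from 9 and uses the classical order, in which the C4'–C5' bond is made first and the ring is closed at oxygen. Knoevenagel condensation of 9 with ethyl acetoacetate (piperidinium acetate, EtOH/H2O) should give 3-acetyl-7-hydroxy-5-[(2R,3R)-3-hydroxybutan-2-yl]-6-methyl-2H-chromen-2-one F3. TBSOTf/2,6-lutidine should give 3-acetyl-7-(TBSO)-5-[(2R,3R)-3-(TBSO)butan-2-yl]-6-methyl-2H-chromen-2-one F4. Its lithium enolate (LiN(SiMe3)2, THF, −78 °C) should be C-acylated by (4S)-4-methyloxetan-2-one in a Claisen-type condensation with acyl–oxygen cleavage of the strained lactone, leaving the stereocentre untouched, to give (5S)-1-[7-(TBSO)-5-[(2R,3R)-3-(TBSO)butan-2-yl]-6-methyl-2-oxo-2H-chromen-3-yl]-5-hydroxyhexane-1,3-dione F5. Catalytic TsOH in CH2Cl2 should cyclodehydrate F5 to 21, where the route is rejoined.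

Step 8. The risk is slow ipso attack of bromine at the electron-poor C3, which would allow bromination of the activated benzo ring at C8. The fallback sets out from 13 and removes the carboxyl group before bromine is introduced. Silver-catalysed protodecarboxylation (Ag2CO3 cat., AcOH, DMSO, 100 °C) should give 7-(TBSO)-5-[(2R,3R)-3-(TBSO)butan-2-yl]-6-methyl-2H-chromen-2-one F6, in which C3=C4 is the most nucleophilic site. Addition of bromine (CH2Cl2, −20 °C) should give 3,4-dibromo-7-(TBSO)-5-[(2R,3R)-3-(TBSO)butan-2-yl]-6-methyl-3,4-dihydro-2H-chromen-2-one F7. Et3N should then remove the acidic C3 proton and the benzylic C4 bromide to give 14, where the route is rejoined.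

Further compounds
F1 | step 11 | 7-[(tert-butyldimethylsilyl)oxy]-5-[(2R,3R)-3-[(tert-butyldimethylsilyl)oxy]butan-2-yl]-3-(1-ethoxyethenyl)-6-methyl-2H-chromen-2-one | Cc1c(O[Si](C)(C)C(C)(C)C)cc2oc(=O)c(C(=C)OCC)cc2c1[C@@H](C)[C@@H](C)O[Si](C)(C)C(C)(C)C
F2 | step 11 | 7-[(tert-butyldimethylsilyl)oxy]-5-[(2R,3R)-3-[(tert-butyldimethylsilyl)oxy]butan-2-yl]-3-(1-ethoxy-1-{[(2S)-4-oxo-4-(pyrrolidin-1-yl)butan-2-yl]oxy}ethyl)-6-methyl-2H-chromen-2-one (ketal carbon as both epimers) | Cc1c(O[Si](C)(C)C(C)(C)C)cc2oc(=O)c(C(C)(OCC)O[C@@H](C)CC(=O)N3CCCC3)cc2c1[C@@H](C)[C@@H](C)O[Si](C)(C)C(C)(C)C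
F3 | step 12 | 3-acetyl-7-hydroxy-5-[(2R,3R)-3-hydroxybutan-2-yl]-6-methyl-2H-chromen-2-one | Cc1c(O)cc2oc(=O)c(C(C)=O)cc2c1[C@@H](C)[C@@H](C)O
F4 | step 12 | 3-acetyl-7-[(tert-butyldimethylsilyl)oxy]-5-[(2R,3R)-3-[(tert-butyldimethylsilyl)oxy]butan-2-yl]-6-methyl-2H-chromen-2-one | Cc1c(O[Si](C)(C)C(C)(C)C)cc2oc(=O)c(C(C)=O)cc2c1[C@@H](C)[C@@H](C)O[Si](C)(C)C(C)(C)C
F5 | step 12 | (5S)-1-[7-[(tert-butyldimethylsilyl)oxy]-5-[(2R,3R)-3-[(tert-butyldimethylsilyl)oxy]butan-2-yl]-6-methyl-2-oxo-2H-chromen-3-yl]-5-hydroxyhexane-1,3-dione | Cc1c(O[Si](C)(C)C(C)(C)C)cc2oc(=O)c(C(=O)CC(=O)C[C@H](C)O)cc2c1[C@@H](C)[C@@H](C)O[Si](C)(C)C(C)(C)C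
F6 | step 8 | 7-[(tert-butyldimethylsilyl)oxy]-5-[(2R,3R)-3-[(tert-butyldimethylsilyl)oxy]butan-2-yl]-6-methyl-2H-chromen-2-one | Cc1c(O[Si](C)(C)C(C)(C)C)cc2oc(=O)ccc2c1[C@@H](C)[C@@H](C)O[Si](C)(C)C(C)(C)C
F7 | step 8 | 3,4-dibromo-7-[(tert-butyldimethylsilyl)oxy]-5-[(2R,3R)-3-[(tert-butyldimethylsilyl)oxy]butan-2-yl]-6-methyl-3,4-dihydro-2H-chromen-2-one (C3 and C4 unassigned) | Cc1c(O[Si](C)(C)C(C)(C)C)cc2OC(=O)C(Br)C(Br)c2c1[C@@H](C)[C@@H](C)O[Si](C)(C)C(C)(C)C
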